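All runs were generated by integration with made-up constants, and the scatter is random.

In a one-step world, target would grow at its opening rate until the reagents ended; these flasks bend far sooner.

| flask | starting material | second substrate | coupling partner | free catalyst | temperature | remark | time |
|---|---|---|---|---|---|---|---|
| Sunday's | 10 mM | 2 equiv | 1.5 equiv | 11 mol% | 95 °C | run made earlier |  |
| Saturday's | 10 mM | 2 equiv | 1.5 equiv | 25 mol% | 106 °C | run made earlier |  |
| Wednesday's | 16 mM | 2 equiv | 1.5 equiv | 16 mol% | 95 °C | run made earlier |  |
| delta | 15 mM | 2.00 equiv | 4.50 equiv | 16 mol% | 100 °C |  | 10 min |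
| gamma | 40 mM | 3.00 equiv | 6.00 equiv | 16 mol% | 100 °C |  | 10 min |
| epsilon | 10 mM | 2.00 equiv | 1.50 equiv | 10 mol% | 100 °C |  | 10 min |
| theta | 10 mM | 2.00 equiv | 1.50 equiv | 16 mol% | 100 °C |  | 10 min |

- Sunday's (time / min: target / %): 0.417: 1.0; 1.33: 4.0; 2.50: 6.6; 4.00: 9.6; 5.00: 10.3
- Saturday's (time / min: target / %): 0.417: 3.9; 0.833: 8.2; 1.33: 11.9; 2.50: 18.7; 5.00: 23.7
- Wednesday's (time / min: target / %): 0.417: 2.6; 0.833: 5.0; 1.33: 8.2; 2.50: 12.1; 5.00: 16.8

(scatter of a reading: 0.3 percentage points)

1. ranking by amount of target, in percent of the starting material charged, from high to low, at 10 min (delta / gamma / epsilon / theta)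
2. the same order at 1.0 min (delta / gamma / epsilon / theta)
3. the amount of target, in percent of the starting material charged of the flask you put first, at 10 min
4. the amount of target, in percent of the starting material charged of the flask you put last, at 10 min

- the earlier runs were read with a standard deviation of 0.3 percentage points

Each reading is best expressed per catalyst charged. If the gain over equal time steps shrinks by a steady fraction, then with a the target at 2.50 min and b at 5.00 min, the series sums to an estimated plateau:

plateau = a·a/(a + a − b)

This gives 15.0% for Sunday's run, 25.5% for Saturday's and 19.8% for Wednesday's, all readings with their scatter. The plateau divided by the catalyst loading is a turnover number; call its mean over these runs the turnover plateau n = 1.21.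

The opening rate per catalyst, from Sunday's and Saturday's runs, which bracket 100 °C, averages 0.334 min⁻¹.

Theta can then be solved at both ends. With the opening rate held, it reaches 53.4% at 10 min. With the plateau reached at once, it stands at 19.3%, which is lower. The two ends meet at τ = n/rate = 3.62 min, and this estimate joins them, with n an estimate and not a bound:

c(target) = n · c(free catalyst, charged) · (1 − exp(−t/τ))

At 10 min this gives theta 18.1% and epsilon 11.3%. At 1.0 min it gives theta 4.66% and epsilon 2.91%.

Wednesday's run at 16 mM opens at 0.375 min⁻¹ per catalyst, faster than Sunday's run at 10 mM and the same temperature. So gamma and delta should lead at 1.0 min, which is shorter than τ. At 10 min, longer than τ, the estimate of n times loading puts theta, delta and gamma level, with epsilon under them.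

The forecast gave gamma > delta > theta > epsilon at 10 min and gamma > delta > theta > epsilon at 1.0 min, with 30% and 12%, holding that “concentration and excess partners favour turnover over death”.

The flasks give delta > gamma > theta > epsilon at 10 min: delta 29.0%, gamma 23.8%, theta 20.8%, epsilon 14.9%. At 1.0 min the order is gamma > delta > theta > epsilon.

    starting material + free catalyst ⇌ catalyst intermediate A (K = 1600 M⁻¹, k = 7.40 M⁻¹ s⁻¹, Ea = 46.0 kJ mol⁻¹, ΔH = −10.0 kJ mol⁻¹)
    coupling partner + catalyst intermediate A → free catalyst + target (k = 1.30 M⁻¹ s⁻¹, Ea = 62.0 kJ mol⁻¹)
    second substrate + free catalyst ⇌ catalyst intermediate B (K = 75.0 M⁻¹, k = 11.0 M⁻¹ s⁻¹, Ea = 36.0 kJ mol⁻¹, ΔH = 10.0 kJ mol⁻¹)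
    coupling partner + catalyst intermediate B → free catalyst + second product (k = 4.50 M⁻¹ s⁻¹, Ea = 69.0 kJ mol⁻¹)
    2 coupling partner → self-condensation product (k = 0.560 M⁻¹ s⁻¹, Ea = 56.0 kJ mol⁻¹)
    (constants at 100 °C)

Theta stands at 1.30 turnovers and delta at 1.81, which is above n. At 10.0 min, delta holds 82.1% of its catalyst as catalyst intermediate A, the resting state, 11.3% as catalyst intermediate B and 6.56% free, while coupling partner is down to 0.520% of its charge. The neighbour of delta charged with 40 mol% of free catalyst reckons at n times loading, 48.4%. That flask gives 45.0%, or 1.12 turnovers, with coupling partner at 0.0312% of its charge.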